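Start from the neighbours eta and alpha: they hold the same substrate and catalyst, but alpha has twice the reagent of eta. Delta repeats the charge of eta and runs on to a later time.

the same everywhere: substrate 0.200 M; free catalyst 0.00100 M

|  | reagent | time |
|---|---|---|
| eta | 0.500 M |  |
| alpha | 1.00 M |  |
| delta | 0.500 M | 170 min |

- eta run (time / min: [product] / M): 11: 0.0253; 22: 0.0453; 33: 0.0640; 44: 0.0784; 54: 0.0914; 65: 0.1001; 76: 0.1089; 87: 0.1185
- alpha run (time / min: [product] / M): 11: 0.0485; 22: 0.0882; 33: 0.1187; 44: 0.1402; 54: 0.1530; 65: 0.1666; 76: 0.1747; 87: 0.1777

(readings scatter by 0.001 M)

- the power of [reagent] that the first rate follows, about the charge of the eta run; measure it at two percent of substrate made into product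
- product in the delta run at 170 min, as a share of the substrate charged
- which of these the readings show (the catalyst wakes slowly / the substrate kills the catalyst / nothing beyond the main steps / the catalyst dies by itself / the two partners rest in a complex)

- Overall: substrate + reagent -> product, with free catalyst as catalyst.
- Constant volume, constant temperature.
- What is held in complexes is read along with the free species.
- An order is taken over about fifteen percent of the charge, up and down.

At the last reading, eta has turned 59.2% of its substrate and alpha 88.8%. At 11 min the readings of alpha and eta stand in a ratio that gives a reagent power of 0.939, so I take the order as near one.

Now remove the reagent from the comparison. Divide the present ratio of reagent to substrate by the same ratio at the start, take the natural logarithm, and divide by the excess of reagent over substrate in the charge. Call this the clock L, the integrated second-order measure of progress. At 11 min the clock of alpha, 0.285 /M, matches that of eta, 0.278 /M. So at 11 min the definition of the clock carries the doubled reagent.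

By 87 min eta reads 2.09 /M and alpha 2.50 /M. Over the stretches before and after 44 min, the pace of eta falls from 0.0248 /M/min to 0.0233 /M/min. Alpha slows as well, from 0.0300 /M/min to 0.0274 /M/min. Both drops are small and carry the scatter of the readings, but taken together I read them as a catalyst that dies by itself. Carrying the late pace of eta on to 170 min puts delta at 4.02 /M, or 79.6%. Treat that as my own estimate, on the high side, since the pace read from eta was still falling.

The forecast gives 1.15, 78.5% and the two partners rest in a complex, on the ground that “the rate is held back when substrate and reagent are both high, which looks like a resting complex”.

The flask gives 1.0, 71.8% and the catalyst dies by itself, so the forecast stands 6.7 percentage points high.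

    free catalyst + substrate ⇌ catalyst-substrate complex, settled at all times (13.20 /M)
    catalyst-substrate complex + reagent → product + free catalyst + by-product (6.840 /M/min)
    free catalyst → spent catalyst (0.02484 /min)

Divide the product step by the death step and time drops out: the clock advances in step with spent catalyst, and for this catalyst charge it tops out at 3.63 /M. Delta stands at 3.10 /M at 170 min, so 85.4% of its catalyst charge is spent, against 68.9% as read from alpha at 87 min and 57.6% as read from eta then. The turning of free catalyst into spent catalyst is the main reason for the shortfall of delta: the delta run without that step reaches 95.7% instead of 71.8%.

(The numbers in the tables are calculated for substances that don't exist.)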